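The strategy rests on reading the 4H‑pyran ring of the cyclopenta[c]pyran core (O2, C1, C7a, C4a, C4, C3) as the [4+2] adduct of an allenyl ketone and an alkyne. The key step is a thermal intramolecular hetero‑Diels–Alder reaction in which the oxadiene O2=C3–C4=C4a adds to the ethynyl group on the C7 carbinol. The pyran and the cyclopentene (C4a, C5, C6, C7, C7a) then close together, while the second allene bond becomes the C4a=C5 ring‑fusion alkene. The precursor is an acyclic 1,3‑diacceptor allene that already carries the ester, the (Z)‑acylmethylidene side chain and the tertiary propargylic alcohol. It is assembled from a 3(2H)‑furanone that masks the cis‑hydroxy‑enone.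

Key step: step 11

Remarks and assumptions:
- Atom locants (C1, O2, C3, C4, C4a, C5, C6, C7, C7a) are those of the cyclopenta[c]pyran core of the target.
- In step 4 the ligand enantiomer is the one that delivers the (S)‑carbinol; the sense of induction is assumed to be assignable and the antipodal ligand is used otherwise.
- Compound 16 is racemic. Its carbinol centre, the furanol carbon of 17 and the allene axis of 17–19 are destroyed later and are left undefined.
- Compounds 18 and 19 are expected to equilibrate with cyclic hemiketals (C7 hydroxyl onto the side‑chain ketone); they are drawn in the open form.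

Step 1
Reactants: 1 (S)-4-benzyloxazolidin-2-one; 2 octanoyl chloride
Product: 3 (S)-4-benzyl-3-octanoyloxazolidin-2-one
Conditions: n-BuLi, THF, −78 °C; then 2, −78 → 0 °C
Reagents that add atoms: none
Why: N‑acylation of the lithiated Evans oxazolidinone by the acid chloride is a standard acyl substitution and forms no stereocentre.

Step 2
Reactants: 3 (S)-4-benzyl-3-octanoyloxazolidin-2-one
Product: 4 (S)-4-benzyl-3-[(2S)-2-methyloctanoyl]oxazolidin-2-one
Conditions: NaHMDS, THF, −78 °C; then MeI, −78 → −40 °C
Reagents that add atoms: iodomethane, CI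
Why: Evans asymmetric alkylation, in which the chelated (Z)‑sodium enolate is methylated on the face opposite the benzyl group, should set the (2S) centre of the side chain.

Step 3
Reactants: 4 (S)-4-benzyl-3-[(2S)-2-methyloctanoyl]oxazolidin-2-one
Product: 5 (2S)-N-methoxy-N,2-dimethyloctanamide
Conditions: Me(MeO)NH·HCl, AlMe3, CH2Cl2, 0 °C → rt
Reagents that add atoms: N,O-dimethylhydroxylamine hydrochloride, CNOC.Cl
Why: Aluminium‑amide transamination of the imide (Weinreb amide formation) should release the auxiliary without exposing the α‑stereocentre to base.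

Step 4
Reactants: 6 methyl pyruvate; 7 ethynyltrimethylsilane
Product: 8 methyl (2S)-2-hydroxy-2-methyl-4-(trimethylsilyl)but-3-ynoate
Conditions: Zn(OTf)2 (20 mol%), (1S,2S)- or (1R,2R)-2-(dimethylamino)-1-(4-nitrophenyl)-3-(tert-butyldimethylsilyloxy)propan-1-ol (22 mol%), Et3N (30 mol%), toluene, 70 °C
Reagents that add atoms: none
Why: Catalytic enantioselective alkynylation of an α‑keto ester by the zinc acetylide should set the tertiary carbinol (the future C7), the face being selected by the chiral zinc amino‑alkoxide complex.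

Step 5
Reactants: 8 methyl (2S)-2-hydroxy-2-methyl-4-(trimethylsilyl)but-3-ynoate
Product: 10 (3S)-3-hydroxy-3-methyl-5-(trimethylsilyl)pent-4-yn-2-one, via Weinreb amide 9 (not isolated)
Conditions: Me(MeO)NH·HCl, i-PrMgCl, THF, −20 °C; then MeMgBr, −20 → 0 °C; aq. NH4Cl
Reagents that add atoms: methylmagnesium bromide, C[Mg]Br
Why: One‑pot Weinreb amidation of the ester by the magnesium amide followed by Grignard addition should stop at the methyl ketone because the chelated tetrahedral adduct survives until work‑up, and the quaternary carbinol cannot epimerise.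

Step 6
Reactants: 10 (3S)-3-hydroxy-3-methyl-5-(trimethylsilyl)pent-4-yn-2-one; 5 (2S)-N-methoxy-N,2-dimethyloctanamide
Product: 12 (2S)-2-methyl-5-[(2S)-octan-2-yl]-2-[(trimethylsilyl)ethynyl]furan-3(2H)-one, via diketone 11 (not isolated)
Conditions: LDA (2.2 equiv), THF, −78 °C; then 5, −78 → 0 °C; then 2 M HCl, THF, rt
Reagents that add atoms: none
Why: Claisen‑type C‑acylation of the alkoxide–enolate dianion (only the methyl group is enolisable) by the Weinreb amide, whose adduct collapses only on work‑up so that the α‑centre of 5 is not exposed to base, should give the α′‑hydroxy‑1,3‑diketone, which undergoes the classical acid cyclodehydration to the 3(2H)‑furanone.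

Step 7
Reactants: 12 (2S)-2-methyl-5-[(2S)-octan-2-yl]-2-[(trimethylsilyl)ethynyl]furan-3(2H)-one
Product: 13 (2S)-2-ethynyl-2-methyl-5-[(2S)-octan-2-yl]furan-3(2H)-one
Conditions: K2CO3 (0.1 equiv), MeOH, 0 °C
Reagents that add atoms: none
Why: Methoxide‑catalysed protodesilylation is selective for the C(sp)–Si bond and, run briefly at low temperature with catalytic base, should leave the vinylogous ester and both stereocentres untouched.

Step 8
Reactants: 14 methyl propiolate; 15 2-methyloxirane (racemic)
Product: 16 methyl 5-hydroxyhex-2-ynoate (racemic)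
Conditions: n-BuLi, THF, −78 °C; BF3·OEt2; then 15, −78 °C
Reagents that add atoms: none
Why: BF3‑promoted opening of the epoxide at its less hindered carbon by the lithium acetylide of the propiolate (Yamaguchi–Hirao alkynylation) should give the δ‑hydroxy ynoate, whose racemic carbinol centre is removed in step 10.

Step 9
Reactants: 13 (2S)-2-ethynyl-2-methyl-5-[(2S)-octan-2-yl]furan-3(2H)-one; 16 methyl 5-hydroxyhex-2-ynoate
Product: 18 methyl 5-hydroxy-2-[(3S,4Z,7S)-3-hydroxy-3,7-dimethyl-6-oxotridec-4-en-1-yn-4-yl]hexa-2,3-dienoate, via furanol adduct 17 (not isolated)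
Conditions: 16, LDA (2 equiv per 16), THF, −78 °C; anhydrous CeCl3; then 13, −78 °C; AcOH quench; 0.5 M HCl, THF, 0 °C
Reagents that add atoms: water, O
Why: γ‑Deprotonation of the ynoate gives an allenyl (cumulenic) enolate whose cerium derivative should add through its α‑carbon to the vinylogous‑ester carbonyl of 13 (aldol‑type 1,2‑addition that creates the allenoate), and dilute acid then ionises the tertiary allylic alcohol to a cyclic oxocarbenium ion that is hydrated at the former enol‑ether carbon (Stork–Danheiser‑type transposition), so that the furanone ring oxygen becomes the C7 hydroxyl and the acyl group is formed syn to C7 on the new C6=CH bond; no stereocentre of the target is set here and the carbinol and allene‑axis isomers converge later.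

Step 10
Reactants: 18 methyl 5-hydroxy-2-[(3S,4Z,7S)-3-hydroxy-3,7-dimethyl-6-oxotridec-4-en-1-yn-4-yl]hexa-2,3-dienoate
Product: 19 methyl 2-[(3S,4Z,7S)-3-hydroxy-3,7-dimethyl-6-oxotridec-4-en-1-yn-4-yl]-5-oxohexa-2,3-dienoate
Conditions: DMP, CH2Cl2, 0 °C; product used at once
Reagents that add atoms: none
Why: Dess–Martin oxidation is selective for the secondary allenylic carbinol (the tertiary hydroxyl cannot react) and its base‑free medium should spare the 1,3‑diacceptor allene.

Step 11
Reactants: 19 methyl 2-[(3S,4Z,7S)-3-hydroxy-3,7-dimethyl-6-oxotridec-4-en-1-yn-4-yl]-5-oxohexa-2,3-dienoate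
Product: 20 methyl (6Z,7R)-7-hydroxy-3,7-dimethyl-6-[(3S)-3-methyl-2-oxononylidene]-6,7-dihydrocyclopenta[c]pyran-5-carboxylate
Conditions: toluene (0.005 M), BHT (cat.), 110 °C, sealed vessel
Reagents that add atoms: none
Why: Proposed new method: the acetyl C=O and the adjacent allene bond C4=C4a form an electron‑poor 1‑oxadiene that should add across the tethered terminal alkyne C7a≡C1 in a thermal intramolecular hetero‑Diels–Alder reaction, forming the O2–C1 and C4a–C7a bonds together while the orthogonal allene bond C4a=C5 survives as the ring‑fusion alkene; the closest known reactions are the intramolecular Diels–Alder reaction of vinylallenes tethered at the allene terminus and the intramolecular oxa‑[4+2] cycloadditions of enones and conjugated ynones with alkynes. The pyran closes in the concerted, probably asynchronous [4+2] mode, and the cyclopentene closes at the same time through the tether C5–C6–C7 as the alkyne carbon C7a bonds to the sp carbon C4a in the plane of the C5 substituents, a five‑membered closure that is exo with respect to both reacting π bonds (5‑exo‑dig at the alkyne). No new stereocentre arises, the C7 carbinol and the side‑chain centre are not touched, and the exocyclic C6=CH geometry is that of 19 (acyl syn to C7), which the O–H···O=C hydrogen bond also favours. The step needs chemoselectivity for the oxadiene over the vinylallene diene and over conjugate addition of the tertiary hydroxyl to C4a: the alkyne can reach only C4a without forming a small or bridged ring, the acyl group is held anti to C5 so that no oxa‑6π closure onto the allene can occur, and neutral, dilute, base‑free conditions disfavour hydroxyl addition, prototropic isomerisation and dimerisation. Release of allene strain and formation of the push–pull conjugated pyran should make the cycloaddition irreversible.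

Compound list
1 | (S)-4-benzyloxazolidin-2-one | O=C1N[C@@H](Cc2ccccc2)CO1 | starting material
2 | octanoyl chloride | CCCCCCCC(=O)Cl | starting material
3 | (S)-4-benzyl-3-octanoyloxazolidin-2-one | CCCCCCCC(=O)N1[C@@H](Cc2ccccc2)COC1=O | intermediate
4 | (S)-4-benzyl-3-[(2S)-2-methyloctanoyl]oxazolidin-2-one | CCCCCC[C@H](C)C(=O)N1[C@@H](Cc2ccccc2)COC1=O | intermediate
5 | (2S)-N-methoxy-N,2-dimethyloctanamide | CCCCCC[C@H](C)C(=O)N(C)OC | intermediate
6 | methyl pyruvate | CC(=O)C(=O)OC | starting material
7 | ethynyltrimethylsilane | C#C[Si](C)(C)C | starting material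
8 | methyl (2S)-2-hydroxy-2-methyl-4-(trimethylsilyl)but-3-ynoate | C[Si](C)(C)C#C[C@](C)(O)C(=O)OC | intermediate
9 | (2S)-2-hydroxy-N-methoxy-N,2-dimethyl-4-(trimethylsilyl)but-3-ynamide (not isolated) | C[Si](C)(C)C#C[C@](C)(O)C(=O)N(C)OC | intermediate
10 | (3S)-3-hydroxy-3-methyl-5-(trimethylsilyl)pent-4-yn-2-one | C[Si](C)(C)C#C[C@](C)(O)C(C)=O | intermediate
11 | (3S,7S)-3-hydroxy-3,7-dimethyl-1-(trimethylsilyl)tridec-1-yne-4,6-dione (not isolated) | C[Si](C)(C)C#C[C@](C)(O)C(=O)CC(=O)[C@@H](C)CCCCCC | intermediate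
12 | (2S)-2-methyl-5-[(2S)-octan-2-yl]-2-[(trimethylsilyl)ethynyl]furan-3(2H)-one | C[Si](C)(C)C#C[C@]1(C)OC(=CC1=O)[C@@H](C)CCCCCC | intermediate
13 | (2S)-2-ethynyl-2-methyl-5-[(2S)-octan-2-yl]furan-3(2H)-one | C#C[C@]1(C)OC(=CC1=O)[C@@H](C)CCCCCC | intermediate
14 | methyl propiolate | C#CC(=O)OC | starting material
15 | 2-methyloxirane (racemic) | CC1CO1 | starting material
16 | methyl 5-hydroxyhex-2-ynoate (racemic) | CC(O)CC#CC(=O)OC | intermediate
17 | methyl 2-{(2S)-2-ethynyl-3-hydroxy-2-methyl-5-[(2S)-octan-2-yl]-2,3-dihydrofuran-3-yl}-5-hydroxyhexa-2,3-dienoate (formed as its metal alkoxide; not isolated) | C#C[C@]1(C)OC(=CC1(O)C(C(=O)OC)=C=CC(C)O)[C@@H](C)CCCCCC | intermediate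
18 | methyl 5-hydroxy-2-[(3S,4Z,7S)-3-hydroxy-3,7-dimethyl-6-oxotridec-4-en-1-yn-4-yl]hexa-2,3-dienoate | CC(O)C=C=C(C(=O)OC)/C(=C/C(=O)[C@@H](C)CCCCCC)[C@@](C)(O)C#C | intermediate
19 | methyl 2-[(3S,4Z,7S)-3-hydroxy-3,7-dimethyl-6-oxotridec-4-en-1-yn-4-yl]-5-oxohexa-2,3-dienoate | CC(=O)C=C=C(C(=O)OC)/C(=C/C(=O)[C@@H](C)CCCCCC)[C@@](C)(O)C#C | intermediate
20 | methyl (6Z,7R)-7-hydroxy-3,7-dimethyl-6-[(3S)-3-methyl-2-oxononylidene]-6,7-dihydrocyclopenta[c]pyran-5-carboxylate | CCCCCC[C@H](C)C(=O)/C=C1/C(C(=O)OC)=C2C=C(C)OC=C2[C@]1(C)O | target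

Total step count: 11. Longest linear sequence: 8 steps (steps 1, 2, 3, 6, 7, 9, 10, 11).

Steps most likely to fail

Step 11 (Proposed new method). The unactivated alkyne may be too weak a 2π partner, so that conjugate addition of the C7 hydroxyl (or of the hemiketal hydroxyl) to the allene carbon C4a, prototropic drift of the allene or dimerisation could outrun the cycloaddition. The fallback replaces the alkyne by an electron‑rich vinyl sulfide, a known class of partner for inverse‑electron‑demand hetero‑Diels–Alder reactions of 1‑oxadienes; it sets out from 13 and comes back at 20. Radical thiol–yne addition of benzenethiol to 13 (AIBN, toluene, 80 °C) should give (2S)-2-methyl-5-[(2S)-octan-2-yl]-2-[2-(phenylsulfanyl)ethenyl]furan-3(2H)-one F1. The conditions of step 9 should convert it, through the furanol adduct methyl 5-hydroxy-2-{(2S)-3-hydroxy-2-methyl-5-[(2S)-octan-2-yl]-2-[2-(phenylsulfanyl)ethenyl]-2,3-dihydrofuran-3-yl}hexa-2,3-dienoate F2 (not isolated), into methyl 5-hydroxy-2-[(3S,4Z,7S)-3-hydroxy-3,7-dimethyl-6-oxo-1-(phenylsulfanyl)trideca-1,4-dien-4-yl]hexa-2,3-dienoate F3. The oxidation of step 10 should then give methyl 2-[(3S,4Z,7S)-3-hydroxy-3,7-dimethyl-6-oxo-1-(phenylsulfanyl)trideca-1,4-dien-4-yl]-5-oxohexa-2,3-dienoate F4. Warming F4 (toluene, 60–80 °C) should give the cycloadduct methyl (6Z,7S)-7-hydroxy-3,7-dimethyl-6-[(3S)-3-methyl-2-oxononylidene]-1-(phenylsulfanyl)-1,6,7,7a-tetrahydrocyclopenta[c]pyran-5-carboxylate F5, again closing both rings in one operation. Acid‑mediated loss of benzenethiol from the O,S‑acetal (PPTS, toluene, 60 °C) should then give 20.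

Step 9. The stabilised allenyl enolate may fail to add to the hindered vinylogous‑ester carbonyl: the aldolate could revert, the enolate could be quenched by proton transfer from the acetylenic C–H, the side‑chain γ‑hydrogen of the furanone could be removed with erosion of the (S) centre, or the ambident enolate could react at its γ‑carbon. The fallback uses an irreversible acetylide addition and installs the ester afterwards by palladium‑catalysed carbonylation; it sets out from 13 and comes back at 18. The cerium acetylide of 4-ethynyl-2,2,5-trimethyl-1,3-dioxolane (n-BuLi, CeCl3, THF, −78 °C) should add to 13 to give (2S)-2-ethynyl-2-methyl-5-[(2S)-octan-2-yl]-3-[(2,2,5-trimethyl-1,3-dioxolan-4-yl)ethynyl]-2,3-dihydrofuran-3-ol F6 (not isolated). Aqueous HCl in THF should effect the same transposition and remove the acetonide to give (3S,4Z,7S)-4-(3,4-dihydroxypent-1-yn-1-yl)-3-hydroxy-3,7-dimethyltridec-4-en-1-yn-6-one F7. 1,1′‑Carbonyldiimidazole should close the vicinal diol to the propargylic cyclic carbonate (3S,4Z,7S)-3-hydroxy-3,7-dimethyl-4-[(5-methyl-2-oxo-1,3-dioxolan-4-yl)ethynyl]tridec-4-en-1-yn-6-one F8. Decarboxylative carbonylation (Pd2(dba)3, PPh3, CO 1 atm, MeOH, rt; ionisation by zerovalent palladium to the allenylpalladium species, CO insertion, methanolysis) should then give 18.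

Step 6. C‑Acylation of the hindered dianion by the α‑branched Weinreb amide may be slow, leaving time for proton transfer, self‑condensation of the enolate or α‑ketol rearrangement of the alkoxide on warming. The fallback replaces the acylation by an aldol addition and an oxidation; it sets out from 5 and 10 and comes back at 11, which is cyclised to 12 by acid as in step 6. Reduction of 5 (LiAlH4, THF, −78 °C) should give (2S)-2-methyloctanal F9. Addition of F9 to the dianion of 10 (LDA, THF, −78 °C) should give (3S,7S)-3,6-dihydroxy-3,7-dimethyl-1-(trimethylsilyl)tridec-1-yn-4-one F10 as a mixture at the new carbinol. Dess–Martin oxidation of the secondary alcohol should then give 11.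

Further compounds
F1 | step 11 | (2S)-2-methyl-5-[(2S)-octan-2-yl]-2-[2-(phenylsulfanyl)ethenyl]furan-3(2H)-one | C[C@@]1(C=CSc2ccccc2)OC(=CC1=O)[C@@H](C)CCCCCC
F2 | step 11 | methyl 5-hydroxy-2-{(2S)-3-hydroxy-2-methyl-5-[(2S)-octan-2-yl]-2-[2-(phenylsulfanyl)ethenyl]-2,3-dihydrofuran-3-yl}hexa-2,3-dienoate | C[C@@]1(C=CSc2ccccc2)OC(=CC1(O)C(C(=O)OC)=C=CC(C)O)[C@@H](C)CCCCCC
F3 | step 11 | methyl 5-hydroxy-2-[(3S,4Z,7S)-3-hydroxy-3,7-dimethyl-6-oxo-1-(phenylsulfanyl)trideca-1,4-dien-4-yl]hexa-2,3-dienoate | CC(O)C=C=C(C(=O)OC)/C(=C/C(=O)[C@@H](C)CCCCCC)[C@@](C)(O)C=CSc1ccccc1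
F4 | step 11 | methyl 2-[(3S,4Z,7S)-3-hydroxy-3,7-dimethyl-6-oxo-1-(phenylsulfanyl)trideca-1,4-dien-4-yl]-5-oxohexa-2,3-dienoate | CC(=O)C=C=C(C(=O)OC)/C(=C/C(=O)[C@@H](C)CCCCCC)[C@@](C)(O)C=CSc1ccccc1
F5 | step 11 | methyl (6Z,7S)-7-hydroxy-3,7-dimethyl-6-[(3S)-3-methyl-2-oxononylidene]-1-(phenylsulfanyl)-1,6,7,7a-tetrahydrocyclopenta[c]pyran-5-carboxylate | CCCCCC[C@H](C)C(=O)/C=C1/C(C(=O)OC)=C2C=C(C)OC(Sc3ccccc3)C2[C@]1(C)O
F6 | step 9 | (2S)-2-ethynyl-2-methyl-5-[(2S)-octan-2-yl]-3-[(2,2,5-trimethyl-1,3-dioxolan-4-yl)ethynyl]-2,3-dihydrofuran-3-ol | C#C[C@]1(C)OC(=CC1(O)C#CC2OC(C)(C)OC2C)[C@@H](C)CCCCCC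
F7 | step 9 | (3S,4Z,7S)-4-(3,4-dihydroxypent-1-yn-1-yl)-3-hydroxy-3,7-dimethyltridec-4-en-1-yn-6-one | CC(O)C(O)C#C/C(=C/C(=O)[C@@H](C)CCCCCC)[C@@](C)(O)C#C
F8 | step 9 | (3S,4Z,7S)-3-hydroxy-3,7-dimethyl-4-[(5-methyl-2-oxo-1,3-dioxolan-4-yl)ethynyl]tridec-4-en-1-yn-6-one | CC1OC(=O)OC1C#C/C(=C/C(=O)[C@@H](C)CCCCCC)[C@@](C)(O)C#C
F9 | step 6 | (2S)-2-methyloctanal | CCCCCC[C@H](C)C=O
F10 | step 6 | (3S,7S)-3,6-dihydroxy-3,7-dimethyl-1-(trimethylsilyl)tridec-1-yn-4-one | C[Si](C)(C)C#C[C@](C)(O)C(=O)CC(O)[C@@H](C)CCCCCC
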